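## Retrosynthetic overview

1. Target numbered as a 2H-chromen-5(4aH)-one: O1, C2 (CMe2), C3=C4, C4a (quaternary, R), C5 (ketone), C6 (isobutyryl), C7 (enol OH), C8 (prenyl), C8a; ring A is the pyran, ring B the carbocycle.
2. Ring B is opened last at C5–C6 (Claisen closure) and at C7–C8; this removes C6, C7 and the isobutyryl group as isobutyrylketene and leaves a monocyclic ring A block with a methyl ester (future C5) on C4a and an exocyclic enol ether C8a=C8.
3. The enol ether comes from a δ-lactone whose carbonyl is the future C8a (homoprenyl Grignard addition, dehydration); the lactone is a cyclic malonate from dimethyl malonate and prenal, and its C4a is set by palladium-catalysed asymmetric deconjugative prenylation.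
4. Order of ring formation: ring A first (as lactone, carried on as cyclic enol ether), ring B last, in one operation, through a transient spiro-fused dihydropyranone.
5. Enabling feature: ring B is a vinylogous ester fused to a β-triketone. C8 is the nucleophilic β-carbon of the O1–C8a=C8 enol ether, C5 sits on the hydrogen-free C4a (an acyl acceptor that cannot enolise or epimerise), and C6 lies between the C7 and isobutyryl carbonyls, so a two-carbon acylketene can be stitched between C8 and C5.

Key step: step 7

Remark: the sense of induction in step 3 cannot be predicted with certainty for this nucleophile, so the (R,R) ligand is written and its antipode would be taken if the first run gave the 3R ester; tautomers and the enol ether geometry of 9 are drawn as the expected major forms.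

## Route

Step 1
Reactants: 1 dimethyl malonate; 2 3-methylbut-2-enal (prenal)
Product: 3 dimethyl 2-(3-methylbut-2-en-1-ylidene)propanedioate
Conditions: piperidine (10 mol %), AcOH (10 mol %), 4 Å MS, toluene, 40 °C
Reagents that add atoms: none
Why: Knoevenagel condensation of the malonate with the aldehyde carbonyl under iminium catalysis with removal of water should give the conjugated dienyl diester; no stereocentre is formed.

Step 2
Reactants: 3 dimethyl 2-(3-methylbut-2-en-1-ylidene)propanedioate
Product: 4 methyl 6,6-dimethyl-2-oxo-5,6-dihydro-2H-pyran-3-carboxylate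
Conditions: 80% aq H2SO4, 0 °C → rt; ice-water
Reagents that add atoms: water, O
Why: Acid-catalysed lactonisation: protonation of the distal trisubstituted alkene gives a tertiary cation that is captured by the carbonyl oxygen of the cis ester (one of the two geminal esters is always cis), and the dialkoxycarbenium ion is hydrolysed with loss of methanol; no stereocentre is formed.

Step 3
Reactants: 4 methyl 6,6-dimethyl-2-oxo-5,6-dihydro-2H-pyran-3-carboxylate; 5 3-methylbut-2-en-1-yl acetate (prenyl acetate)
Product: 6 methyl (3S)-6,6-dimethyl-3-(3-methylbut-2-en-1-yl)-2-oxo-3,6-dihydro-2H-pyran-3-carboxylate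
Conditions: [Pd(C3H5)Cl]2 (2.5 mol %), (R,R)-DACH-phenyl Trost ligand (7.5 mol %), Cs2CO3 (1.2 equiv), toluene, 0 °C → rt
Reagents that add atoms: none
Why: Tsuji–Trost asymmetric allylic alkylation: γ-deprotonation of the alkylidene malonate gives a planar cyclic dienolate that attacks the unsubstituted terminus of the π-prenyl complex of divalent palladium (formed from 5 and the zerovalent palladium–ligand catalyst) at C3, C5 being shielded by the adjacent gem-dimethyl carbon, and the chiral pocket of the ligand selects the enolate face and so sets the quaternary centre (3S here, R at C4a of the target, the descriptor changing only because the CIP ranks of the two carbonyl carbons swap later).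

Step 4
Reactants: 6 methyl (3S)-6,6-dimethyl-3-(3-methylbut-2-en-1-yl)-2-oxo-3,6-dihydro-2H-pyran-3-carboxylate; 7 5-bromo-2-methylpent-2-ene
Product: 8 methyl (3R)-2-hydroxy-6,6-dimethyl-3-(3-methylbut-2-en-1-yl)-2-(4-methylpent-3-en-1-yl)-3,6-dihydro-2H-pyran-3-carboxylate (lactol, both C2 epimers)
Conditions: 7, Mg, THF, rt; then 6, THF, −78 °C; sat. aq NH4Cl, −78 °C → rt
Reagents that add atoms: 4-methylpent-3-en-1-ylmagnesium bromide (made in the flask from 7 and Mg), CC(C)=CCC[Mg]Br
Why: Grignard 1,2-addition to the lactone carbonyl, which as a six-membered lactone is more electrophilic than the methyl ester on the same quaternary carbon; there is no α-hydrogen to remove and the adduct should be held as the cyclic magnesium hemiketal until the cold quench, and the new hemiketal centre C2 forms unselectively and is destroyed in step 5.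

Step 5
Reactants: 8 methyl (3R)-2-hydroxy-6,6-dimethyl-3-(3-methylbut-2-en-1-yl)-2-(4-methylpent-3-en-1-yl)-3,6-dihydro-2H-pyran-3-carboxylate
Product: 9 methyl (2Z,3R)-6,6-dimethyl-3-(3-methylbut-2-en-1-yl)-2-(4-methylpent-3-en-1-ylidene)-3,6-dihydro-2H-pyran-3-carboxylate
Conditions: PPTS (10 mol %), 4 Å MS, toluene, 50 °C
Reagents that add atoms: none
Why: Acid-catalysed dehydration of the lactol through its cyclic oxocarbenium ion; because C3 is quaternary the proton can only be lost from the side chain, giving the exocyclic enol ether, expected Z (chain cis to the ring oxygen, away from C3), a geometry that is lost again in step 7 while C3 is untouched.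

Step 6
Reactants: 10 2,2-dimethyl-1,3-dioxane-4,6-dione (Meldrum's acid); 11 2-methylpropanoyl chloride
Product: 12 5-(1-hydroxy-2-methylpropylidene)-2,2-dimethyl-1,3-dioxane-4,6-dione
Conditions: pyridine (2.2 equiv), CH2Cl2, 0 °C → rt; dil. HCl wash
Reagents that add atoms: none
Why: C-acylation of the acidic methylene of Meldrum's acid by the acid chloride with pyridine as base, the standard entry to acyl Meldrum's acids, which exist as the enol and release acylketenes on heating.

Step 7
Reactants: 9 methyl (2Z,3R)-6,6-dimethyl-3-(3-methylbut-2-en-1-yl)-2-(4-methylpent-3-en-1-ylidene)-3,6-dihydro-2H-pyran-3-carboxylate; 12 5-(1-hydroxy-2-methylpropylidene)-2,2-dimethyl-1,3-dioxane-4,6-dione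
Product: 16 (4aR)-7-hydroxy-2,2-dimethyl-4a,8-bis(3-methylbut-2-en-1-yl)-6-(2-methylpropanoyl)-2H-chromen-5(4aH)-one, via isobutyrylketene 13 (not isolated), via spiroketal 14 (not isolated), via diketone ester 15 (not isolated)
Conditions: 12 (2 equiv, added slowly), toluene, 100 °C; then 0 °C, NaOMe (5 equiv), MeOH, 0 → 50 °C; aq. HCl
Reagents that add atoms: none
Why: Proposed new method: thermolysis of 12 releases isobutyrylketene 13, which should be captured by the electron-rich C8=C8a enol ether of 9 in an inverse-demand hetero-Diels–Alder reaction (C7–C8 and O–C8a bonds) to give spiroketal 14; methoxide then removes the C8–H next to the new ketone and expels the diketone enolate oxygen from the spiro carbon (E1cB, retro-oxa-Michael) to unmask vinylogous ester 15, whose doubly activated C6 attacks the C5 methyl ester in a Claisen (Dieckmann) closure driven by formation of the β-triketone enolate. The closest known reaction types are the [4+2] capture of acylketenes from acyl Meldrum's acids by enol ethers to give 2-alkoxy-2,3-dihydropyran-4-ones and the base-mediated Claisen cyclisation of 3,5,7-triketo esters to acylphloroglucinols. Ring closures: the transient dihydropyranone ring by [4+2] cycloaddition, ring B by 6-exo-trig attack of C6 on C5. No stereocentre is created in 16: the spiro carbon and C8 of 14 form as mixtures and are erased on ring opening, and C4a, which has no hydrogen and no bond made or broken, keeps its configuration. The step needs acylation at C8 only (the enol ether is the sole alkene nucleophilic enough for the acylketene), retention of the O1–C8a bond on ring opening (the diketone enolate is a far better leaving group than the tertiary alkoxide), and C- over O-acylation in the closure (an enol lactone is reopened by methoxide, the triketone enolate is the thermodynamic sink, and the quaternary C4a excludes any aldol alternative); the C8=C8a geometry should equilibrate through reversible re-closure to 14.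

## Compound list

1 | dimethyl malonate | COC(=O)CC(=O)OC | starting material
2 | 3-methylbut-2-enal (prenal) | CC(C)=CC=O | starting material
3 | dimethyl 2-(3-methylbut-2-en-1-ylidene)propanedioate | COC(=O)C(=CC=C(C)C)C(=O)OC | intermediate
4 | methyl 6,6-dimethyl-2-oxo-5,6-dihydro-2H-pyran-3-carboxylate | COC(=O)C1=CCC(C)(C)OC1=O | intermediate
5 | 3-methylbut-2-en-1-yl acetate (prenyl acetate) | CC(=O)OCC=C(C)C | starting material
6 | methyl (3S)-6,6-dimethyl-3-(3-methylbut-2-en-1-yl)-2-oxo-3,6-dihydro-2H-pyran-3-carboxylate | COC(=O)[C@]1(CC=C(C)C)C=CC(C)(C)OC1=O | intermediate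
7 | 5-bromo-2-methylpent-2-ene | CC(C)=CCCBr | starting material
8 | methyl (3R)-2-hydroxy-6,6-dimethyl-3-(3-methylbut-2-en-1-yl)-2-(4-methylpent-3-en-1-yl)-3,6-dihydro-2H-pyran-3-carboxylate (C2 epimers, not specified) | COC(=O)[C@]1(CC=C(C)C)C=CC(C)(C)OC1(O)CCC=C(C)C | intermediate
9 | methyl (2Z,3R)-6,6-dimethyl-3-(3-methylbut-2-en-1-yl)-2-(4-methylpent-3-en-1-ylidene)-3,6-dihydro-2H-pyran-3-carboxylate | COC(=O)[C@]1(CC=C(C)C)C=CC(C)(C)O/C1=C\CC=C(C)C | intermediate
10 | 2,2-dimethyl-1,3-dioxane-4,6-dione (Meldrum's acid) | CC1(C)OC(=O)CC(=O)O1 | starting material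
11 | 2-methylpropanoyl chloride | CC(C)C(Cl)=O | starting material
12 | 5-(1-hydroxy-2-methylpropylidene)-2,2-dimethyl-1,3-dioxane-4,6-dione | CC(C)C(O)=C1C(=O)OC(C)(C)OC1=O | intermediate
13 | 4-methyl-3-oxopent-1-en-1-one (isobutyrylketene) | CC(C)C(=O)C=C=O | intermediate
14 | methyl (11R)-8,8-dimethyl-5,11-bis(3-methylbut-2-en-1-yl)-4-oxo-2-(propan-2-yl)-1,7-dioxaspiro[5.5]undeca-2,9-diene-11-carboxylate (C5 and spiro C6 not specified) | COC(=O)[C@]1(CC=C(C)C)C=CC(C)(C)OC12OC(C(C)C)=CC(=O)C2CC=C(C)C | intermediate
15 | methyl (3R)-2-(2,9-dimethyl-6,8-dioxodec-2-en-5-ylidene)-6,6-dimethyl-3-(3-methylbut-2-en-1-yl)-3,6-dihydro-2H-pyran-3-carboxylate (enol ether geometry not specified, equilibrating) | COC(=O)[C@]1(CC=C(C)C)C=CC(C)(C)OC1=C(CC=C(C)C)C(=O)CC(=O)C(C)C | intermediate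
16 | (4aR)-7-hydroxy-2,2-dimethyl-4a,8-bis(3-methylbut-2-en-1-yl)-6-(2-methylpropanoyl)-2H-chromen-5(4aH)-one | CC(C)=CCC1=C2OC(C)(C)C=C[C@@]2(CC=C(C)C)C(=O)C(C(=O)C(C)C)=C1O | target

Total step count: 7
Longest linear sequence: 6 (steps 1, 2, 3, 4, 5, 7)

## Steps most likely to fail

**Step 7 (proposed new method).** Capture of the short-lived acylketene by the hindered trisubstituted enol ether may lose to ketene dimerisation or to acid-induced decomposition of the enol ether by the strongly acidic 12, and the closure may stall at O-acylation. The fallback uses known reactions only, sets out from 9 and returns at 15, which is then closed to 16. Compound 9 would be C-acylated at C8 with oxalyl chloride (CH2Cl2, 0 °C → rt) to methyl (3R)-2-(1-chloro-6-methyl-1,2-dioxohept-5-en-3-ylidene)-6,6-dimethyl-3-(3-methylbut-2-en-1-yl)-3,6-dihydro-2H-pyran-3-carboxylate F1. On warming in toluene F1 should lose carbon monoxide to give methyl (3R)-2-(1-chloro-5-methyl-1-oxohex-4-en-2-ylidene)-6,6-dimethyl-3-(3-methylbut-2-en-1-yl)-3,6-dihydro-2H-pyran-3-carboxylate F2. Soft-enolisation C-acylation of 3-methylbutan-2-one with F2 (MgBr2·OEt2, iPr2NEt, CH2Cl2) would give 15, now isolated. Compound 15 would then be cyclised to 16 in a separate Claisen step under equilibrating conditions (NaOMe, MeOH).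

**Step 3.** Facial discrimination of the dienolate may be insufficient, linear and branched allylation may compete, and the zerovalent palladium catalyst may ionise the tertiary allylic lactone of the product. The fallback sets out from 4 and returns at 6. A palladium-free racemic deconjugative prenylation (prenyl bromide, K2CO3, acetone) would give 6 together with its enantiomer, methyl (3R)-6,6-dimethyl-3-(3-methylbut-2-en-1-yl)-2-oxo-3,6-dihydro-2H-pyran-3-carboxylate F3. The two would be separated by preparative chromatography on a chiral stationary phase and F3 discarded.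

**Step 4.** The Grignard reagent may attack the methyl ester instead of the lactone, or the tetrahedral magnesium alkoxide may collapse, after which the freed tertiary alkoxide can transfer onto the ester or a second addition can occur. The fallback sets out from 6 and 7 and returns at 9, by-passing 8, through a Julia–Kocienski-type olefination of the lactone carbonyl. Compound 7 and 2-mercaptobenzothiazole (K2CO3, DMF) would give 2-[(4-methylpent-3-en-1-yl)sulfanyl]-1,3-benzothiazole F4. Oxidation (H2O2, (NH4)6Mo7O24, EtOH) would give 2-[(4-methylpent-3-en-1-yl)sulfonyl]-1,3-benzothiazole F5. Deprotonation of F5 with LiN(SiMe3)2 in THF at −78 °C in the presence of 6, followed by DBU, should deliver 9 directly by Smiles rearrangement and elimination.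

## Further compounds

F1 | step 7 | methyl (3R)-2-(1-chloro-6-methyl-1,2-dioxohept-5-en-3-ylidene)-6,6-dimethyl-3-(3-methylbut-2-en-1-yl)-3,6-dihydro-2H-pyran-3-carboxylate | COC(=O)[C@]1(CC=C(C)C)C=CC(C)(C)OC1=C(CC=C(C)C)C(=O)C(Cl)=O
F2 | step 7 | methyl (3R)-2-(1-chloro-5-methyl-1-oxohex-4-en-2-ylidene)-6,6-dimethyl-3-(3-methylbut-2-en-1-yl)-3,6-dihydro-2H-pyran-3-carboxylate | COC(=O)[C@]1(CC=C(C)C)C=CC(C)(C)OC1=C(CC=C(C)C)C(Cl)=O
F3 | step 3 | methyl (3R)-6,6-dimethyl-3-(3-methylbut-2-en-1-yl)-2-oxo-3,6-dihydro-2H-pyran-3-carboxylate | COC(=O)[C@@]1(CC=C(C)C)C=CC(C)(C)OC1=O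
F4 | step 4 | 2-[(4-methylpent-3-en-1-yl)sulfanyl]-1,3-benzothiazole | CC(C)=CCCSc1nc2ccccc2s1
F5 | step 4 | 2-[(4-methylpent-3-en-1-yl)sulfonyl]-1,3-benzothiazole | CC(C)=CCCS(=O)(=O)c1nc2ccccc2s1
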